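**Retrosynthetic overview**
- The target is unmasked by global desilylation of a tetra-O-silyl adduct.
- The cyclohexene ring is formed last, by a chiral-anion-controlled cationic [4+2] between a 6-dienyl chromane-2,4-dione and a flavylium salt (a cis-locked chalcone equivalent); this sets the all-cis triad.
- The diene comes from 5-OH-directed C6 iodination and Suzuki dienylation of the (S)-3-aryl-3-prenylchromane-2,4-dione.
- The quaternary centre (first stereocentre) is set by asymmetric Pd-catalysed C3-prenylation of an achiral 3-aryl-4-hydroxycoumarin.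
- The pyranone ring is formed first, by Hoesch acylation of phloroglucinol and carbonylative lactonisation.

Assumption: the SMILES is read literally, i.e. (3S) quaternary centre and an all-cis (1S,5R,6R) cyclohexene triad (benzoyl cis to both flanking aryl groups), and the target is taken to be isolable in the open chromane-2,4-dione/ketone form drawn.

**Step 1**
Reactants: 1 phloroglucinol; 2 2-[2,4-bis(benzyloxy)phenyl]acetonitrile
Product: 4 2-[2,4-bis(benzyloxy)phenyl]-1-(2,4,6-trihydroxyphenyl)ethan-1-one, via ketiminium chloride 3 (not isolated)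
Conditions: ZnCl2 (1.2 equiv), HCl (g), Et2O, 0 °C, 24 h; then H2O, 100 °C, 1 h
Reagents that add atoms: water (O)
Why: Houben–Hoesch acylation, in which the activated nitrile acylates the symmetric, very electron-rich phloroglucinol once (the iminium salt precipitates), the benzyl ethers survive cold anhydrous HCl, and hydrolysis gives the ketone; no stereocentre.

**Step 2**
Reactants: 4
Product: 6 3-[2,4-bis(benzyloxy)phenyl]-4,5,7-trihydroxy-2H-chromen-2-one, via biscarbonate coumarin 5 (not isolated)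
Conditions: ClCO2Me (4 equiv), K2CO3 (6 equiv), acetone, 56 °C; then 2 M NaOH, MeOH, 0 → 23 °C; 1 M HCl
Reagents that add atoms: methyl chloroformate (COC(=O)Cl)
Why: Classical deoxybenzoin-to-4-hydroxycoumarin synthesis, in which the phenols are methoxycarbonylated, the benzylic ketone enolate undergoes intramolecular Claisen-type C-acylation on an ortho carbonate (both ortho positions are equivalent on symmetric ring A), and the two remaining aryl carbonates are saponified while the 4-hydroxycoumarin anion resists hydroxide.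

**Step 3**
Reactants: 6
Product: 7 3-(2,4-dihydroxyphenyl)-4,5,7-trihydroxy-2H-chromen-2-one
Conditions: H2 (1 atm), Pd/C (10 wt%), EtOAc–MeOH, 23 °C
Reagents that add atoms: none
Why: Neutral hydrogenolysis of the two benzyl ethers frees the 2'-hydroxyl without the acid or heat that would dehydrate a 3-(2-hydroxyaryl)-4-hydroxycoumarin to a coumestan, and the enolic C3=C4 bond is not reduced.

**Step 4**
Reactants: 7; 8 3-methylbut-2-en-1-yl acetate (prenyl acetate)
Product: 9 (3S)-3-(2,4-dihydroxyphenyl)-5,7-dihydroxy-3-(3-methylbut-2-en-1-yl)chromane-2,4-dione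
Conditions: Pd2(dba)3·CHCl3 (2.5 mol%), (R,R)-DACH-phenyl Trost ligand [(1R,2R)-N,N'-bis(2-diphenylphosphinobenzoyl)cyclohexane-1,2-diamine] (7.5 mol%), THF, 0 → 23 °C
Reagents that add atoms: none
Why: Tsuji–Trost asymmetric allylic alkylation, in which only the vinylogous acid (pKa about 5, far below the phenols) is ionised by the released acetate, any O-prenyl ether re-ionises, and the enolate attacks the unsubstituted terminus of the dimethylallyl–palladium complex inside the chiral ligand pocket to set the C3 quaternary centre as (S) (ligand sense assigned by analogy to cyclic β-dicarbonyl nucleophiles, with the antipodal ligand used in the same step if the sense proves reversed).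

**Step 5**
Reactants: 9
Product: 10 (3S)-3-[2,4-bis(tert-butyldimethylsilyloxy)phenyl]-7-(tert-butyldimethylsilyloxy)-5-hydroxy-3-(3-methylbut-2-en-1-yl)chromane-2,4-dione
Conditions: TBSCl (3.3 equiv), i-Pr2NEt (4 equiv), DMF, 0 °C
Reagents that add atoms: tert-butyldimethylsilyl chloride (CC(C)(C)[Si](C)(C)Cl)
Why: Chemoselective phenol silylation, in which the three unchelated phenols react while the 5-OH, hydrogen-bonded to the C4 ketone, stays free, and the non-nucleophilic amine spares the aryl lactone; C3 is untouched.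

**Step 6**
Reactants: 10
Product: 11 (3S)-3-[2,4-bis(tert-butyldimethylsilyloxy)phenyl]-7-(tert-butyldimethylsilyloxy)-5-hydroxy-6-iodo-3-(3-methylbut-2-en-1-yl)chromane-2,4-dione
Conditions: BnNMe3 ICl2 (1.05 equiv), CaCO3 (2 equiv), CH2Cl2–MeOH 5:2, 0 → 23 °C
Reagents that add atoms: benzyltrimethylammonium dichloroiodate (C[N+](C)(C)Cc1ccccc1.Cl[I-]Cl)
Why: Electrophilic aromatic iodination ortho to the only free, chelated phenol (the 5-hydroxy-7-alkoxyflavone precedent gives C6 iodides with this reagent), with aryl silyl ethers inert in the absence of a Lewis acid and the prenyl alkene slower than the phenol.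

**Step 7**
Reactants: 12 2-methylbut-1-en-3-yne
Product: 13 (E)-4,4,5,5-tetramethyl-2-(3-methylbuta-1,3-dien-1-yl)-1,3,2-dioxaborolane
Conditions: pinacolborane (1.1 equiv), Cp2Zr(H)Cl (5 mol%), Et3N (10 mol%), neat, 60 °C, sealed tube
Reagents that add atoms: pinacolborane (B1OC(C)(C)C(C)(C)O1)
Why: Zirconium-catalysed syn hydroboration of the terminal alkyne puts boron on the terminal carbon and gives the E-dienylboronate.

**Step 8**
Reactants: 11; 13
Product: 14 (3S)-3-[2,4-bis(tert-butyldimethylsilyloxy)phenyl]-7-(tert-butyldimethylsilyloxy)-5-hydroxy-6-[(1E)-3-methylbuta-1,3-dien-1-yl]-3-(3-methylbut-2-en-1-yl)chromane-2,4-dione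
Conditions: Pd(OAc)2 (5 mol%), SPhos (10 mol%), K3PO4 (2 equiv), THF–H2O 10:1, 40 °C
Reagents that add atoms: none
Why: Suzuki–Miyaura coupling of the aryl iodide with retention of the E-alkene geometry, under mild phosphate conditions chosen to spare the silyl ethers and the lactone.

**Step 9**
Reactants: 14
Product: 15 (3S)-3-[2,4-bis(tert-butyldimethylsilyloxy)phenyl]-7-(tert-butyldimethylsilyloxy)-6-[(1E)-3-methylbuta-1,3-dien-1-yl]-3-(3-methylbut-2-en-1-yl)-5-(triethylsilyloxy)chromane-2,4-dione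
Conditions: TESOTf (1.3 equiv), 2,6-lutidine (2.5 equiv), CH2Cl2, −78 °C
Reagents that add atoms: triethylsilyl trifluoromethanesulfonate (CC[Si](CC)(CC)OS(=O)(=O)C(F)(F)F)
Why: A silyl triflate with a hindered base caps the chelated, hindered 5-OH so that it cannot trap the cationic intermediate of step 11 as a cyclic ketal.

**Step 10**
Reactants: 16 2,4-dihydroxybenzaldehyde; 17 1-(2,4-dihydroxyphenyl)ethan-1-one
Product: 18 2-(2,4-dihydroxyphenyl)-7-hydroxychromenylium chloride
Conditions: HCl (g), EtOAc, 0 → 23 °C, 48 h; filtration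
Reagents that add atoms: hydrogen chloride (Cl)
Why: Classical flavylium synthesis, in which acid-mediated aldol condensation is followed by cyclodehydration of the salicylaldehyde-derived phenol onto the ketone and the salt precipitates.

**Step 11**
Reactants: 15; 18
Product: 21 (3S)-3-[2,4-bis(tert-butyldimethylsilyloxy)phenyl]-7-(tert-butyldimethylsilyloxy)-6-[(1S,5R,6R)-6-(2,4-dihydroxybenzoyl)-5-(2,4-dihydroxyphenyl)-3-methylcyclohex-2-en-1-yl]-3-(3-methylbut-2-en-1-yl)-5-(triethylsilyloxy)chromane-2,4-dione, via oxocarbenium cycloadduct 19 (not isolated), via hemiketal 20 (not isolated)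
Conditions: 18 (1.5 equiv), TRIP [3,3'-bis(2,4,6-triisopropylphenyl)-1,1'-binaphthyl-2,2'-diyl hydrogen phosphate] (10 mol%, whichever enantiomer leads to the 1S,5R,6R triad), Na2HPO4 (1.5 equiv), H2O (5 equiv), PhCF3–CH2Cl2 4:1, 0 → 23 °C, 48 h
Reagents that add atoms: water (O)
Why: Proposed new method: chiral-anion phase-transfer [4+2] of a flavylium ion, in which the lipophilic phosphate carries insoluble 18 into solution as a hydrogen-bonded chiral ion pair, the diene CH2 terminus adds to the electrophilic C4 on its Re face and the allyl cation closes onto C3 in an endo, concerted-asynchronous (or rapid stepwise) fashion so that the cis ring fusion fixes C5/C6 and the endo approach places the C1 aryl cis to both, then water adds to 19 to give hemiketal 20, which opens to the chelated o-hydroxyaryl ketone and releases the acid (buffered by Na2HPO4); the closest known reactions are chiral phosphate and anion-binding additions to benzopyrylium and oxocarbenium ions and cationic Diels–Alder reactions.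

**Step 12**
Reactants: 21
Product: 22 (3S)-6-[(1S,5R,6R)-6-(2,4-dihydroxybenzoyl)-5-(2,4-dihydroxyphenyl)-3-methylcyclohex-2-en-1-yl]-3-(2,4-dihydroxyphenyl)-5,7-dihydroxy-3-(3-methylbut-2-en-1-yl)chromane-2,4-dione
Conditions: HF·pyridine (excess), THF, 0 °C
Reagents that add atoms: none
Why: Fluoride cleavage of the four aryl silyl ethers under weakly acidic, non-nucleophilic conditions that neither open the chromane-2,4-dione nor enolise the C6 ketone, so no stereocentre is touched.

**Compound list**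
1 | phloroglucinol | Oc1cc(O)cc(O)c1 | starting material
2 | 2-[2,4-bis(benzyloxy)phenyl]acetonitrile | N#CCc1ccc(OCc2ccccc2)cc1OCc1ccccc1 | starting material
3 | 2-[2,4-bis(benzyloxy)phenyl]-1-(2,4,6-trihydroxyphenyl)ethan-1-iminium chloride | [Cl-].[NH2+]=C(Cc1ccc(OCc2ccccc2)cc1OCc1ccccc1)c1c(O)cc(O)cc1O | intermediate (not isolated)
4 | 2-[2,4-bis(benzyloxy)phenyl]-1-(2,4,6-trihydroxyphenyl)ethan-1-one | O=C(Cc1ccc(OCc2ccccc2)cc1OCc1ccccc1)c1c(O)cc(O)cc1O | intermediate
5 | 3-[2,4-bis(benzyloxy)phenyl]-4-hydroxy-5,7-bis(methoxycarbonyloxy)-2H-chromen-2-one | COC(=O)Oc1cc(OC(=O)OC)c2c(O)c(-c3ccc(OCc4ccccc4)cc3OCc3ccccc3)c(=O)oc2c1 | intermediate (not isolated)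
6 | 3-[2,4-bis(benzyloxy)phenyl]-4,5,7-trihydroxy-2H-chromen-2-one | Oc1cc(O)c2c(O)c(-c3ccc(OCc4ccccc4)cc3OCc3ccccc3)c(=O)oc2c1 | intermediate
7 | 3-(2,4-dihydroxyphenyl)-4,5,7-trihydroxy-2H-chromen-2-one | Oc1cc(O)c2c(O)c(-c3ccc(O)cc3O)c(=O)oc2c1 | intermediate
8 | 3-methylbut-2-en-1-yl acetate | CC(=O)OCC=C(C)C | starting material
9 | (3S)-3-(2,4-dihydroxyphenyl)-5,7-dihydroxy-3-(3-methylbut-2-en-1-yl)chromane-2,4-dione | CC(C)=CC[C@@]1(c2ccc(O)cc2O)C(=O)Oc2cc(O)cc(O)c2C1=O | intermediate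
10 | (3S)-3-[2,4-bis(TBS-oxy)phenyl]-7-(TBS-oxy)-5-hydroxy-3-prenylchromane-2,4-dione | CC(C)=CC[C@@]1(c2ccc(O[Si](C)(C)C(C)(C)C)cc2O[Si](C)(C)C(C)(C)C)C(=O)Oc2cc(O[Si](C)(C)C(C)(C)C)cc(O)c2C1=O | intermediate
11 | (3S)-6-iodo analogue of 10 | CC(C)=CC[C@@]1(c2ccc(O[Si](C)(C)C(C)(C)C)cc2O[Si](C)(C)C(C)(C)C)C(=O)Oc2cc(O[Si](C)(C)C(C)(C)C)c(I)c(O)c2C1=O | intermediate
12 | 2-methylbut-1-en-3-yne | C#CC(C)=C | starting material
13 | (E)-4,4,5,5-tetramethyl-2-(3-methylbuta-1,3-dien-1-yl)-1,3,2-dioxaborolane | CC(=C)/C=C/B1OC(C)(C)C(C)(C)O1 | intermediate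
14 | (3S)-6-[(1E)-3-methylbuta-1,3-dien-1-yl] analogue of 10 (5-OH free) | CC(C)=CC[C@@]1(c2ccc(O[Si](C)(C)C(C)(C)C)cc2O[Si](C)(C)C(C)(C)C)C(=O)Oc2cc(O[Si](C)(C)C(C)(C)C)c(/C=C/C(C)=C)c(O)c2C1=O | intermediate
15 | (3S)-5-(triethylsilyloxy) derivative of 14 | CC(C)=CC[C@@]1(c2ccc(O[Si](C)(C)C(C)(C)C)cc2O[Si](C)(C)C(C)(C)C)C(=O)Oc2cc(O[Si](C)(C)C(C)(C)C)c(/C=C/C(C)=C)c(O[Si](CC)(CC)CC)c2C1=O | intermediate
16 | 2,4-dihydroxybenzaldehyde | O=Cc1ccc(O)cc1O | starting material
17 | 1-(2,4-dihydroxyphenyl)ethan-1-one | CC(=O)c1ccc(O)cc1O | starting material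
18 | 2-(2,4-dihydroxyphenyl)-7-hydroxychromenylium chloride | [Cl-].Oc1ccc(c(O)c1)-c1ccc2ccc(O)cc2[o+]1 | intermediate
19 | cis-fused 6-aryl-6a,7,10,10a-tetrahydrobenzo[c]chromen-5-ium cycloadduct (all-cis at the cyclohexene carbons; cation) | CC(C)=CC[C@@]1(c2ccc(O[Si](C)(C)C(C)(C)C)cc2O[Si](C)(C)C(C)(C)C)C(=O)Oc2cc(O[Si](C)(C)C(C)(C)C)c([C@H]3C=C(C)C[C@@H](c4ccc(O)cc4[O+]=5)[C@H]3C5c3ccc(O)cc3O)c(O[Si](CC)(CC)CC)c2C1=O | intermediate (not isolated)
20 | corresponding 6-hydroxy-6H-benzo[c]chromene hemiketal (C6 epimers) | CC(C)=CC[C@@]1(c2ccc(O[Si](C)(C)C(C)(C)C)cc2O[Si](C)(C)C(C)(C)C)C(=O)Oc2cc(O[Si](C)(C)C(C)(C)C)c([C@H]3C=C(C)C[C@@H](c4ccc(O)cc4O5)[C@H]3C5(O)c3ccc(O)cc3O)c(O[Si](CC)(CC)CC)c2C1=O | intermediate (not isolated)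
21 | (3S)-6-[(1S,5R,6R)-6-(2,4-dihydroxybenzoyl)-5-(2,4-dihydroxyphenyl)-3-methylcyclohex-2-en-1-yl] tetra-O-silyl chromane-2,4-dione | CC(C)=CC[C@@]1(c2ccc(O[Si](C)(C)C(C)(C)C)cc2O[Si](C)(C)C(C)(C)C)C(=O)Oc2cc(O[Si](C)(C)C(C)(C)C)c([C@H]3C=C(C)C[C@@H](c4ccc(O)cc4O)[C@H]3C(=O)c3ccc(O)cc3O)c(O[Si](CC)(CC)CC)c2C1=O | intermediate
22 | (3S)-6-[(1S,5R,6R)-6-(2,4-dihydroxybenzoyl)-5-(2,4-dihydroxyphenyl)-3-methylcyclohex-2-en-1-yl]-3-(2,4-dihydroxyphenyl)-5,7-dihydroxy-3-(3-methylbut-2-en-1-yl)chromane-2,4-dione | CC(C)=CC[C@@]1(c2ccc(O)cc2O)C(=O)Oc2cc(O)c([C@H]3C=C(C)C[C@@H](c4ccc(O)cc4O)[C@H]3C(=O)c3ccc(O)cc3O)c(O)c2C1=O | target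

**Step count and risks**
Total: 12 steps. Longest linear sequence: 10 steps (1–6, 8, 9, 11, 12).

The three steps most likely to fail are steps 11, 4 and 6.

Step 11 (the proposed new reaction) may be too slow with the donor-substituted flavylium, may close exo, or may lose the cation to ketal formation or to hydration of 18 to the chalcone. The fallback uses known chemistry and sets out from 15. Commercial (E)-2,2',4,4'-tetrahydroxychalcone F1 is silylated with TBSCl and i-Pr2NEt to the 2'-hydroxy tris-silyl chalcone F2, whose chelated 2'-OH stays free. F2 and 15 are combined in the established chiral boron-promoted Diels–Alder reaction of 2'-hydroxychalcones (B(OPh)3 and the appropriate VANOL enantiomer), and the exo (1S,5R,6S) trans,trans adduct F3 is separated from the endo isomer. F3 is then epimerised at C6 against thermodynamics: KN(SiMe3)2 (2.2 equiv, THF, −78 °C) forms the phenoxide–enolate, and kinetic protonation with 2,6-di-tert-butylphenol occurs on the face away from the two cis aryl groups (the classical ketonisation selectivity of 2-aryl-1-aroylcyclohexanes), giving the all-cis hexasilyl ketone F4. HF·pyridine then removes all silyl groups, and the fallback rejoins the route at 22.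

Step 4 may give O- or C-prenylation of the free phenols or low enantioselectivity on the unprotected pentaol. The fallback sets out from 7, which is silylated first (TBSCl, i-Pr2NEt; the labile 4-O-silyl group is lost on aqueous work-up and the peri 5-OH is left free) to the tris-silyl 4,5-dihydroxycoumarin F5. F5 is C-prenylated under chiral phase-transfer conditions (prenyl bromide, a C2-symmetric binaphthyl spiro-ammonium bromide of the Maruoka type, solid K2CO3, toluene, −20 °C), so that ion pairing rather than a palladium allyl complex controls the quaternary centre. This rejoins the route at 10.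

Step 6 may iodinate C8, the prenyl alkene, or ring B. The fallback sets out from 10 and uses the strictly ortho-selective magnesium phenoxide formylation (MgCl2, Et3N, paraformaldehyde, MeCN, 60 °C) to give the 6-formyl compound F6. Wittig olefination of F6 with the ylide from (2-methylallyl)triphenylphosphonium chloride and KN(SiMe3)2 (THF, −78 °C), followed by iodine-catalysed equilibration to the E-diene, rejoins the route at 14 and bypasses 11 and 13.

Further compounds
F1 | step 11 | (E)-2,2',4,4'-tetrahydroxychalcone | O=C(/C=C/c1ccc(O)cc1O)c1ccc(O)cc1O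
F2 | step 11 | (E)-3-[2,4-bis(tert-butyldimethylsilyloxy)phenyl]-1-[4-(tert-butyldimethylsilyloxy)-2-hydroxyphenyl]prop-2-en-1-one | O=C(/C=C/c1ccc(O[Si](C)(C)C(C)(C)C)cc1O[Si](C)(C)C(C)(C)C)c1ccc(O[Si](C)(C)C(C)(C)C)cc1O
F3 | step 11 | exo (1S,5R,6S) hexasilyl Diels–Alder adduct of 15 and F2 | CC(C)=CC[C@@]1(c2ccc(O[Si](C)(C)C(C)(C)C)cc2O[Si](C)(C)C(C)(C)C)C(=O)Oc2cc(O[Si](C)(C)C(C)(C)C)c([C@H]3C=C(C)C[C@@H](c4ccc(O[Si](C)(C)C(C)(C)C)cc4O[Si](C)(C)C(C)(C)C)[C@@H]3C(=O)c3ccc(O[Si](C)(C)C(C)(C)C)cc3O)c(O[Si](CC)(CC)CC)c2C1=O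
F4 | step 11 | all-cis (1S,5R,6R) hexasilyl ketone (C6 epimer of F3) | CC(C)=CC[C@@]1(c2ccc(O[Si](C)(C)C(C)(C)C)cc2O[Si](C)(C)C(C)(C)C)C(=O)Oc2cc(O[Si](C)(C)C(C)(C)C)c([C@H]3C=C(C)C[C@@H](c4ccc(O[Si](C)(C)C(C)(C)C)cc4O[Si](C)(C)C(C)(C)C)[C@H]3C(=O)c3ccc(O[Si](C)(C)C(C)(C)C)cc3O)c(O[Si](CC)(CC)CC)c2C1=O
F5 | step 4 | 3-[2,4-bis(tert-butyldimethylsilyloxy)phenyl]-7-(tert-butyldimethylsilyloxy)-4,5-dihydroxy-2H-chromen-2-one | CC(C)(C)[Si](C)(C)Oc1cc(O)c2c(O)c(-c3ccc(O[Si](C)(C)C(C)(C)C)cc3O[Si](C)(C)C(C)(C)C)c(=O)oc2c1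
F6 | step 6 | (3S)-3-[2,4-bis(tert-butyldimethylsilyloxy)phenyl]-7-(tert-butyldimethylsilyloxy)-6-formyl-5-hydroxy-3-(3-methylbut-2-en-1-yl)chromane-2,4-dione | CC(C)=CC[C@@]1(c2ccc(O[Si](C)(C)C(C)(C)C)cc2O[Si](C)(C)C(C)(C)C)C(=O)Oc2cc(O[Si](C)(C)C(C)(C)C)c(C=O)c(O)c2C1=O
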